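**Retrosynthetic overview**
1. Target ⇐ C7 benzyl ether / C11 alcohol series ⇐ tetracyclic alkene 34. The C11–O and C12–H bonds come from hydroboration, and the oxepane from C16–O–C3 etherification.
2. 34 ⇐ tricyclic ketone 25, with C18 from MeMgCl on a C3 ketone and C15 from hydroboration of a C14 isopropenyl group.
3. Cyclohexene and tetrahydrofuran together ⇐ intramolecular Diels–Alder reaction of oxonene tetraene 24 (C1–C10 and C13–C14 bonds).
4. Oxonene ⇐ ring-closing metathesis (C4=C5) of diene 17 ⇐ key Evans syn glycolate aldol (C2–C3 bond) of imide 12 (fragment 1, C5–C10 plus C1–C2) with acrolein (fragment 2).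
5. Fragment 1 ⇐ malic-acid-derived acetonide alcohol 1 by Brown allylation. Ring order: oxonene, then cyclohexene + tetrahydrofuran, then oxepane.

Notation: positions carry cladiellin numbers (carbocycle C1–C10, ether bridge C2–O–C9, cyclohexane C1/C10–C14, side chain C15–C17 on C14, C18 on C3, C20 on C12). "Core" means this oxygen-bridged tricycle with H-1/H-10 cis, both trans to H-2/H-9, the C14 substituent trans to C2, in the absolute sense of the target.
Assumption: the configuration of the temporary C7 carbinol (oxidised in the last step) is free and is fixed as S.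

**Step 1**
Reactants: 1 2-[(4S)-2,2-dimethyl-1,3-dioxolan-4-yl]ethanol
Product: 2 2-[(4S)-2,2-dimethyl-1,3-dioxolan-4-yl]acetaldehyde
Conditions: TEMPO (10 mol %), PhI(OAc)2, CH2Cl2, rt
Reagents that add atoms: none
Why: TEMPO/PhI(OAc)2 oxidation stops at the aldehyde and leaves the acetonide and the chiral-pool C9 stereocentre untouched.

**Step 2**
Reactants: 2 2-[(4S)-2,2-dimethyl-1,3-dioxolan-4-yl]acetaldehyde
Product: 3 (2S)-1-[(4S)-2,2-dimethyl-1,3-dioxolan-4-yl]pent-4-en-2-ol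
Conditions: (−)-Ipc2B(allyl) [from (+)-α-pinene], Et2O, −78 °C; then NaOH, H2O2
Reagents that add atoms: (−)-B-allyldiisopinocampheylborane, C=CCB([C@@H]1C[C@@H]2C[C@H]([C@H]1C)C2(C)C)[C@@H]1C[C@@H]2C[C@H]([C@H]1C)C2(C)C
Why: Brown asymmetric carbonyl allylation through a chair six-membered transition state sets the temporary C7 carbinol as S under reagent control.

**Step 3**
Reactants: 3 (2S)-1-[(4S)-2,2-dimethyl-1,3-dioxolan-4-yl]pent-4-en-2-ol
Product: 4 (4S)-4-[(2S)-2-(benzyloxy)pent-4-en-1-yl]-2,2-dimethyl-1,3-dioxolane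
Conditions: NaH, BnBr, Bu4NI (cat.), THF, 0 °C to rt
Reagents that add atoms: benzyl bromide, BrCc1ccccc1
Why: Williamson etherification installs a benzyl ether that survives every later step until the final hydrogenolysis.

**Step 4**
Reactants: 4 (4S)-4-[(2S)-2-(benzyloxy)pent-4-en-1-yl]-2,2-dimethyl-1,3-dioxolane
Product: 5 (2S,4S)-4-(benzyloxy)hept-6-ene-1,2-diol
Conditions: AcOH/H2O (4:1), 45 °C
Reagents that add atoms: none
Why: Mild acetal hydrolysis frees the 1,2-diol without affecting the benzyl ether or the alkene.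

**Step 5**
Reactants: 5 (2S,4S)-4-(benzyloxy)hept-6-ene-1,2-diol
Product: 7 (2S,4S)-4-(benzyloxy)-1-[(4-methoxybenzyl)oxy]hept-6-en-2-ol, via dibutylstannylene acetal 6 (not isolated)
Conditions: Bu2SnO, toluene, reflux (Dean–Stark); then 4-methoxybenzyl chloride, Bu4NI, toluene, 90 °C
Reagents that add atoms: 4-methoxybenzyl chloride, COc1ccc(CCl)cc1
Why: Stannylene-acetal activation directs alkylation to the primary oxygen and leaves the C9 hydroxyl free for the ether bridge.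

**Step 6**
Reactants: 7 (2S,4S)-4-(benzyloxy)-1-[(4-methoxybenzyl)oxy]hept-6-en-2-ol; 8 bromoacetic acid
Product: 9 2-{[(2S,4S)-4-(benzyloxy)-1-[(4-methoxybenzyl)oxy]hept-6-en-2-yl]oxy}acetic acid
Conditions: NaH (3 equiv), THF/DMF, 0 °C to rt; aq. HCl work-up
Reagents that add atoms: none
Why: Williamson etherification of the sodium alkoxide with sodium bromoacetate forms the C9–O–C2 ether at a primary carbon, so C9 keeps its configuration.

**Step 7**
Reactants: 9 2-{[(2S,4S)-4-(benzyloxy)-1-[(4-methoxybenzyl)oxy]hept-6-en-2-yl]oxy}acetic acid; 10 (R)-4-benzyl-1,3-oxazolidin-2-one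
Product: 12 (4R)-4-benzyl-3-(2-{[(2S,4S)-4-(benzyloxy)-1-[(4-methoxybenzyl)oxy]hept-6-en-2-yl]oxy}acetyl)-1,3-oxazolidin-2-one, via mixed pivalic anhydride 11 (not isolated)
Conditions: PivCl, Et3N, THF, −20 °C; then 10, LiCl, rt
Reagents that add atoms: none
Why: N-acylation of the Evans auxiliary through the mixed anhydride occurs at the less hindered glycolyl carbonyl.

**Step 8 (key step)**
Reactants: 12 (4R)-4-benzyl-3-(2-{[(2S,4S)-4-(benzyloxy)-1-[(4-methoxybenzyl)oxy]hept-6-en-2-yl]oxy}acetyl)-1,3-oxazolidin-2-one; 13 acrolein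
Product: 15 (4R)-4-benzyl-3-[(2R,3S)-2-{[(2S,4S)-4-(benzyloxy)-1-[(4-methoxybenzyl)oxy]hept-6-en-2-yl]oxy}-3-hydroxypent-4-enoyl]-1,3-oxazolidin-2-one, via Z boron enolate 14 (not isolated)
Conditions: Bu2BOTf, Et3N, CH2Cl2, −78 to 0 °C; acrolein, −78 to 0 °C; pH 7 buffer, MeOH, H2O2
Reagents that add atoms: none
Why: In this Evans syn glycolate aldol the Z boron enolate reacts through a Zimmerman–Traxler chair on the face opposite the auxiliary benzyl group, forming the C2–C3 bond and setting C2 as required for the tetrahydrofuran (the C3 carbinol is oxidised later).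

**Step 9**
Reactants: 15 (4R)-4-benzyl-3-[(2R,3S)-2-{[(2S,4S)-4-(benzyloxy)-1-[(4-methoxybenzyl)oxy]hept-6-en-2-yl]oxy}-3-hydroxypent-4-enoyl]-1,3-oxazolidin-2-one
Product: 16 (2R,3S)-2-{[(2S,4S)-4-(benzyloxy)-1-[(4-methoxybenzyl)oxy]hept-6-en-2-yl]oxy}-3-hydroxy-N-methoxy-N-methylpent-4-enamide
Conditions: AlMe3, MeNH(OMe)·HCl, CH2Cl2, −20 to 0 °C
Reagents that add atoms: N,O-dimethylhydroxylamine hydrochloride, CNOC.Cl
Why: Aluminium-amide transamination of the β-hydroxy imide, assisted by the free hydroxyl, gives the Weinreb amide without epimerising C2.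

**Step 10**
Reactants: 16 (2R,3S)-2-{[(2S,4S)-4-(benzyloxy)-1-[(4-methoxybenzyl)oxy]hept-6-en-2-yl]oxy}-3-hydroxy-N-methoxy-N-methylpent-4-enamide
Product: 17 (2R,3S)-2-{[(2S,4S)-4-(benzyloxy)-1-[(4-methoxybenzyl)oxy]hept-6-en-2-yl]oxy}-3-[(tert-butyldimethylsilyl)oxy]-N-methoxy-N-methylpent-4-enamide
Conditions: TBSOTf, 2,6-lutidine, CH2Cl2, −78 to 0 °C
Reagents that add atoms: tert-butyldimethylsilyl triflate, CC(C)(C)[Si](C)(C)OS(=O)(=O)C(F)(F)F
Why: Silylation protects the allylic C3 hydroxyl in a form orthogonal to the benzyl and 4-methoxybenzyl ethers.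

**Step 11**
Reactants: 17 (2R,3S)-2-{[(2S,4S)-4-(benzyloxy)-1-[(4-methoxybenzyl)oxy]hept-6-en-2-yl]oxy}-3-[(tert-butyldimethylsilyl)oxy]-N-methoxy-N-methylpent-4-enamide
Product: 18 (2R,3S,4Z,7S,9S)-7-(benzyloxy)-3-[(tert-butyldimethylsilyl)oxy]-N-methoxy-9-{[(4-methoxybenzyl)oxy]methyl}-N-methyl-2,3,6,7,8,9-hexahydrooxonine-2-carboxamide
Conditions: second-generation Grubbs catalyst RuCl2(=CHPh)(H2IMes)(PCy3) (5–10 mol %), CH2Cl2 (2 mM), 40 °C
Reagents that add atoms: none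
Why: Ring-closing metathesis gives the nine-membered Z-oxonene, helped by the gauche preferences of the 1,2-dioxygenated C2–C3 unit and the ether oxygen that fold the two olefin arms together.

**Step 12**
Reactants: 18 (2R,3S,4Z,7S,9S)-7-(benzyloxy)-3-[(tert-butyldimethylsilyl)oxy]-N-methoxy-9-{[(4-methoxybenzyl)oxy]methyl}-N-methyl-2,3,6,7,8,9-hexahydrooxonine-2-carboxamide
Product: 19 (2R,3S,4Z,7S,9S)-7-(benzyloxy)-3-[(tert-butyldimethylsilyl)oxy]-9-(hydroxymethyl)-N-methoxy-N-methyl-2,3,6,7,8,9-hexahydrooxonine-2-carboxamide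
Conditions: DDQ, CH2Cl2/pH 7 buffer, 0 °C
Reagents that add atoms: none
Why: Oxidative cleavage by DDQ removes the electron-rich 4-methoxybenzyl ether selectively in the presence of the benzyl ether, the silyl ether and the ring alkene.

**Step 13**
Reactants: 19 (2R,3S,4Z,7S,9S)-7-(benzyloxy)-3-[(tert-butyldimethylsilyl)oxy]-9-(hydroxymethyl)-N-methoxy-N-methyl-2,3,6,7,8,9-hexahydrooxonine-2-carboxamide
Product: 21 (2R,3S,4Z,7S,9S)-7-(benzyloxy)-3-[(tert-butyldimethylsilyl)oxy]-N-methoxy-N-methyl-9-[(1E)-3-oxobut-1-en-1-yl]-2,3,6,7,8,9-hexahydrooxonine-2-carboxamide, via oxonene aldehyde 20 (not isolated)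
Conditions: TEMPO (10 mol %), PhI(OAc)2, CH2Cl2, rt; then Ph3P=CHC(O)CH3 (3 equiv), 40 °C
Reagents that add atoms: 1-(triphenylphosphoranylidene)propan-2-one, CC(=O)C=P(c1ccccc1)(c1ccccc1)c1ccccc1
Why: One-pot alcohol oxidation and Wittig olefination with the stabilised ylide gives the E-enone (C10=C11, C12 carbonyl) and avoids handling the α-alkoxy aldehyde.

**Step 14**
Reactants: 21 (2R,3S,4Z,7S,9S)-7-(benzyloxy)-3-[(tert-butyldimethylsilyl)oxy]-N-methoxy-N-methyl-9-[(1E)-3-oxobut-1-en-1-yl]-2,3,6,7,8,9-hexahydrooxonine-2-carboxamide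
Product: 22 (2R,3S,4Z,7S,9S)-7-(benzyloxy)-3-[(tert-butyldimethylsilyl)oxy]-N-methoxy-N-methyl-9-[(1E)-3-methylbuta-1,3-dien-1-yl]-2,3,6,7,8,9-hexahydrooxonine-2-carboxamide
Conditions: Ph3PCH3Br, KOt-Bu, THF, 0 °C; then 21, −78 to 0 °C
Reagents that add atoms: methyltriphenylphosphonium bromide, C[P+](c1ccccc1)(c1ccccc1)c1ccccc1.[Br-]
Why: Wittig methylenation of the ketone, which is far more electrophilic than the Weinreb amide, completes the 2-methyl-1,3-diene.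

**Step 15**
Reactants: 22 (2R,3S,4Z,7S,9S)-7-(benzyloxy)-3-[(tert-butyldimethylsilyl)oxy]-N-methoxy-N-methyl-9-[(1E)-3-methylbuta-1,3-dien-1-yl]-2,3,6,7,8,9-hexahydrooxonine-2-carboxamide
Product: 23 (2R,3S,4Z,7S,9S)-7-(benzyloxy)-3-[(tert-butyldimethylsilyl)oxy]-9-[(1E)-3-methylbuta-1,3-dien-1-yl]-2,3,6,7,8,9-hexahydrooxonine-2-carbaldehyde
Conditions: i-Bu2AlH, THF, −78 °C; Rochelle salt work-up
Reagents that add atoms: none
Why: Reduction of the Weinreb amide stops at the aldehyde because the chelated tetrahedral intermediate survives until work-up.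

**Step 16**
Reactants: 23 (2R,3S,4Z,7S,9S)-7-(benzyloxy)-3-[(tert-butyldimethylsilyl)oxy]-9-[(1E)-3-methylbuta-1,3-dien-1-yl]-2,3,6,7,8,9-hexahydrooxonine-2-carbaldehyde
Product: 25 14-acetyl-7-(benzyloxy)-3-[(tert-butyldimethylsilyl)oxy]-12-methyl core 4Z,11-diene (C3/C7 as in 18), via tetraene enone 24 (not isolated)
Conditions: Ph3P=CHC(O)CH3, toluene, rt to 60 °C
Reagents that add atoms: 1-(triphenylphosphoranylidene)propan-2-one, CC(=O)C=P(c1ccccc1)(c1ccccc1)c1ccccc1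
Why: Wittig olefination gives the E-enone, which undergoes intramolecular Diels–Alder reaction with the diene held cis across the ring oxygen; the exo transition state on the face away from C3 and C8 sets C1 and C10, and the E geometry sets C14 trans to C2.

**Step 17**
Reactants: 25 14-acetyl-7-(benzyloxy)-3-[(tert-butyldimethylsilyl)oxy]-12-methyl core 4Z,11-diene
Product: 26 14-acetyl-7-(benzyloxy)-3-[(tert-butyldimethylsilyl)oxy]-12-methyl core 11-ene
Conditions: H2 (1 atm), RhCl(PPh3)3 (10 mol %), benzene/EtOH, rt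
Reagents that add atoms: none
Why: Homogeneous hydrogenation reduces the cis-disubstituted C4=C5 bond and leaves the trisubstituted C11=C12 bond and the benzyl ether intact.

**Step 18**
Reactants: 26 14-acetyl-7-(benzyloxy)-3-[(tert-butyldimethylsilyl)oxy]-12-methyl core 11-ene
Product: 27 7-(benzyloxy)-3-[(tert-butyldimethylsilyl)oxy]-12-methyl-14-(prop-1-en-2-yl) core 11-ene
Conditions: Ph3PCH3Br, KOt-Bu, THF, 0 °C to rt
Reagents that add atoms: methyltriphenylphosphonium bromide, C[P+](c1ccccc1)(c1ccccc1)c1ccccc1.[Br-]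
Why: Wittig methylenation converts the methyl ketone into the isopropenyl group (C15=C16), with C14 remaining in its more stable equatorial configuration.

**Step 19**
Reactants: 27 7-(benzyloxy)-3-[(tert-butyldimethylsilyl)oxy]-12-methyl-14-(prop-1-en-2-yl) core 11-ene
Product: 28 7-(benzyloxy)-12-methyl-14-(prop-1-en-2-yl) core 11-en-3-ol
Conditions: Bu4NF, THF, rt to 45 °C
Reagents that add atoms: none
Why: Fluoride cleaves the only silyl ether and releases the C3 alcohol.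

**Step 20**
Reactants: 28 7-(benzyloxy)-12-methyl-14-(prop-1-en-2-yl) core 11-en-3-ol
Product: 29 7-(benzyloxy)-12-methyl-14-(prop-1-en-2-yl) core 11-en-3-one
Conditions: Dess–Martin periodinane, CH2Cl2, 0 °C to rt
Reagents that add atoms: none
Why: Dess–Martin oxidation gives the C3 ketone under neutral conditions that do not epimerise the α-alkoxy centre C2.

**Step 21**
Reactants: 29 7-(benzyloxy)-12-methyl-14-(prop-1-en-2-yl) core 11-en-3-one
Product: 30 (3S)-7-(benzyloxy)-3,12-dimethyl-14-(prop-1-en-2-yl) core 11-en-3-ol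
Conditions: MeMgCl, THF, −78 to 0 °C; aq. NH4Cl
Reagents that add atoms: methylmagnesium chloride, C[Mg]Cl
Why: Grignard addition is expected to occur past the small H-2 on the carbonyl face turned away from the cyclohexene, which puts the new hydroxyl on the C14 side as the oxepane requires; this facial preference is substrate-controlled and not certain.

**Step 22**
Reactants: 30 (3S)-7-(benzyloxy)-3,12-dimethyl-14-(prop-1-en-2-yl) core 11-en-3-ol
Product: 32 (3S,15R)-7-(benzyloxy)-3,12-dimethyl-14-(1-hydroxypropan-2-yl) core 11-en-3-ol, via C16 borane 31 (not isolated)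
Conditions: 9-BBN (3 equiv), THF, 0 °C to rt; then NaOH, H2O2
Reagents that add atoms: hydrogen peroxide, OO
Why: Hydroboration–oxidation with 9-BBN touches only the 1,1-disubstituted alkene; with H-14 eclipsing the C=CH2 bond, hydrogen is expected to add to C15 on the face away from the more substituted C1 branch, giving 15R.

**Step 23**
Reactants: 32 (3S,15R)-7-(benzyloxy)-3,12-dimethyl-14-(1-hydroxypropan-2-yl) core 11-en-3-ol
Product: 34 (15R)-7-(benzyloxy)-3,12-dimethyl-3,16-epoxy core 11-ene (oxepane tetracycle), via primary triflate 33 (not isolated)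
Conditions: Tf2O, 2,6-lutidine, CH2Cl2, −78 to 0 °C
Reagents that add atoms: none
Why: Selective triflation of the primary alcohol is followed by intramolecular SN2 displacement by the tertiary C3 hydroxyl (7-exo-tet Williamson closure), forming the oxepane without touching a stereocentre.

**Step 24**
Reactants: 34 (15R)-7-(benzyloxy)-3,12-dimethyl-3,16-epoxy core 11-ene
Product: 36 (11S,12R)-7-(benzyloxy)-3,12-dimethyl-3,16-epoxy core 11-ol, via C11 borane 35 (not isolated)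
Conditions: BH3·THF, THF, 0 °C to rt; then NaOH, H2O2
Reagents that add atoms: hydrogen peroxide, OO
Why: Hydroboration–oxidation places boron at the less substituted C11 and hydrogen at C12 syn from the convex face opposite the pseudoaxial C10–C9 bond, which sets the C12 methyl as in the target and gives the 11-epi alcohol.

**Step 25**
Reactants: 36 (11S,12R)-7-(benzyloxy)-3,12-dimethyl-3,16-epoxy core 11-ol
Product: 37 (12R)-7-(benzyloxy)-3,12-dimethyl-3,16-epoxy core 11-one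
Conditions: Dess–Martin periodinane, CH2Cl2, 0 °C to rt
Reagents that add atoms: none
Why: Neutral Dess–Martin oxidation gives the C11 ketone without epimerising the adjacent C12 or C10 centres.

**Step 26**
Reactants: 37 (12R)-7-(benzyloxy)-3,12-dimethyl-3,16-epoxy core 11-one
Product: 38 (11R,12R)-7-(benzyloxy)-3,12-dimethyl-3,16-epoxy core 11-ol
Conditions: NaBH4, MeOH/CH2Cl2, −40 to 0 °C
Reagents that add atoms: none
Why: Hydride attacks axially from the same convex face (anti to the axial C12 methyl and the C10–C9 bond), so the hydroxyl emerges equatorial and cis to the C12 methyl, inverting C11 to the target configuration.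

**Step 27**
Reactants: 38 (11R,12R)-7-(benzyloxy)-3,12-dimethyl-3,16-epoxy core 11-ol
Product: 39 (11R,12R)-7-(benzyloxy)-3,12-dimethyl-3,16-epoxy core 11-yl acetate
Conditions: Ac2O, DMAP (cat.), pyridine, CH2Cl2, rt
Reagents that add atoms: acetic anhydride, CC(=O)OC(C)=O
Why: DMAP-catalysed acylation of the only free (equatorial secondary) hydroxyl installs the C11 acetate.

**Step 28**
Reactants: 39 (11R,12R)-7-(benzyloxy)-3,12-dimethyl-3,16-epoxy core 11-yl acetate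
Product: 40 (11R,12R)-7-hydroxy-3,12-dimethyl-3,16-epoxy core 11-yl acetate
Conditions: H2 (1 atm), Pd(OH)2/C, EtOAc, rt
Reagents that add atoms: none
Why: Hydrogenolysis removes the benzyl ether once no alkene remains, and spares the acetate and the three ring ethers.

**Step 29**
Reactants: 40 (11R,12R)-7-hydroxy-3,12-dimethyl-3,16-epoxy core 11-yl acetate
Product: 41 target, (1S,2S,3S,9S,10R,11R,12R,14S,15R)-11-acetoxy-3,12-dimethyl-3,16-epoxy core 7-one
Conditions: Dess–Martin periodinane, CH2Cl2, 0 °C to rt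
Reagents that add atoms: none
Why: Neutral Dess–Martin oxidation unveils the C7 ketone last, so the base-sensitive β-alkoxy ketone is never exposed to elimination conditions.

**Compound list**
1 | 2-[(4S)-2,2-dimethyl-1,3-dioxolan-4-yl]ethanol | OCC[C@H]1COC(C)(C)O1 | starting material
2 | 2-[(4S)-2,2-dimethyl-1,3-dioxolan-4-yl]acetaldehyde | O=CC[C@H]1COC(C)(C)O1 | intermediate
3 | (2S)-1-[(4S)-2,2-dimethyl-1,3-dioxolan-4-yl]pent-4-en-2-ol | C=CC[C@H](O)C[C@H]1COC(C)(C)O1 | intermediate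
4 | (4S)-4-[(2S)-2-(benzyloxy)pent-4-en-1-yl]-2,2-dimethyl-1,3-dioxolane | C=CC[C@H](OCc1ccccc1)C[C@H]1COC(C)(C)O1 | intermediate
5 | (2S,4S)-4-(benzyloxy)hept-6-ene-1,2-diol | C=CC[C@H](OCc1ccccc1)C[C@H](O)CO | intermediate
6 | (4S)-4-[(2S)-2-(benzyloxy)pent-4-en-1-yl]-2,2-dibutyl-1,3,2-dioxastannolane (not isolated) | C=CC[C@H](OCc1ccccc1)C[C@H]1CO[Sn](CCCC)(CCCC)O1 | intermediate
7 | (2S,4S)-4-(benzyloxy)-1-[(4-methoxybenzyl)oxy]hept-6-en-2-ol | C=CC[C@H](OCc1ccccc1)C[C@H](O)COCc1ccc(OC)cc1 | intermediate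
8 | bromoacetic acid | OC(=O)CBr | starting material
9 | 2-{[(2S,4S)-4-(benzyloxy)-1-[(4-methoxybenzyl)oxy]hept-6-en-2-yl]oxy}acetic acid | C=CC[C@H](OCc1ccccc1)C[C@H](OCC(=O)O)COCc1ccc(OC)cc1 | intermediate
10 | (R)-4-benzyl-1,3-oxazolidin-2-one | O=C1N[C@H](Cc2ccccc2)CO1 | starting material
11 | mixed anhydride of 9 with pivalic acid (not isolated) | C=CC[C@H](OCc1ccccc1)C[C@H](OCC(=O)OC(=O)C(C)(C)C)COCc1ccc(OC)cc1 | intermediate
12 | (4R)-4-benzyl-3-(2-{[(2S,4S)-4-(benzyloxy)-1-[(4-methoxybenzyl)oxy]hept-6-en-2-yl]oxy}acetyl)-1,3-oxazolidin-2-one | C=CC[C@H](OCc1ccccc1)C[C@H](OCC(=O)N1[C@H](Cc2ccccc2)COC1=O)COCc1ccc(OC)cc1 | intermediate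
13 | acrolein (prop-2-enal) | C=CC=O | starting material
14 | Z dibutylboron enolate of 12 (not isolated) | C=CC[C@H](OCc1ccccc1)C[C@H](O/C=C(\OB(CCCC)CCCC)N1[C@H](Cc2ccccc2)COC1=O)COCc1ccc(OC)cc1 | intermediate
15 | (4R)-4-benzyl-3-[(2R,3S)-2-{[(2S,4S)-4-(benzyloxy)-1-[(4-methoxybenzyl)oxy]hept-6-en-2-yl]oxy}-3-hydroxypent-4-enoyl]-1,3-oxazolidin-2-one | C=CC[C@H](OCc1ccccc1)C[C@@H](COCc1ccc(OC)cc1)O[C@H]([C@@H](O)C=C)C(=O)N1[C@H](Cc2ccccc2)COC1=O | intermediate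
16 | (2R,3S)-2-{[(2S,4S)-4-(benzyloxy)-1-[(4-methoxybenzyl)oxy]hept-6-en-2-yl]oxy}-3-hydroxy-N-methoxy-N-methylpent-4-enamide | C=CC[C@H](OCc1ccccc1)C[C@@H](COCc1ccc(OC)cc1)O[C@H]([C@@H](O)C=C)C(=O)N(C)OC | intermediate
17 | (2R,3S)-2-{[(2S,4S)-4-(benzyloxy)-1-[(4-methoxybenzyl)oxy]hept-6-en-2-yl]oxy}-3-[(tert-butyldimethylsilyl)oxy]-N-methoxy-N-methylpent-4-enamide | C=CC[C@H](OCc1ccccc1)C[C@@H](COCc1ccc(OC)cc1)O[C@H]([C@@H](O[Si](C)(C)C(C)(C)C)C=C)C(=O)N(C)OC | intermediate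
18 | (2R,3S,4Z,7S,9S)-7-(benzyloxy)-3-[(tert-butyldimethylsilyl)oxy]-N-methoxy-9-{[(4-methoxybenzyl)oxy]methyl}-N-methyl-2,3,6,7,8,9-hexahydrooxonine-2-carboxamide | CC(C)(C)[Si](C)(C)O[C@H]1/C=C\C[C@H](OCc2ccccc2)C[C@@H](COCc2ccc(OC)cc2)O[C@H]1C(=O)N(C)OC | intermediate
19 | (2R,3S,4Z,7S,9S)-7-(benzyloxy)-3-[(tert-butyldimethylsilyl)oxy]-9-(hydroxymethyl)-N-methoxy-N-methyl-2,3,6,7,8,9-hexahydrooxonine-2-carboxamide | CC(C)(C)[Si](C)(C)O[C@H]1/C=C\C[C@H](OCc2ccccc2)C[C@@H](CO)O[C@H]1C(=O)N(C)OC | intermediate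
20 | (2R,3S,4Z,7S,9S)-7-(benzyloxy)-3-[(tert-butyldimethylsilyl)oxy]-9-formyl-N-methoxy-N-methyl-2,3,6,7,8,9-hexahydrooxonine-2-carboxamide (not isolated) | CC(C)(C)[Si](C)(C)O[C@H]1/C=C\C[C@H](OCc2ccccc2)C[C@@H](C=O)O[C@H]1C(=O)N(C)OC | intermediate
21 | (2R,3S,4Z,7S,9S)-7-(benzyloxy)-3-[(tert-butyldimethylsilyl)oxy]-N-methoxy-N-methyl-9-[(1E)-3-oxobut-1-en-1-yl]-2,3,6,7,8,9-hexahydrooxonine-2-carboxamide | CC(C)(C)[Si](C)(C)O[C@H]1/C=C\C[C@H](OCc2ccccc2)C[C@@H](/C=C/C(C)=O)O[C@H]1C(=O)N(C)OC | intermediate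
22 | (2R,3S,4Z,7S,9S)-7-(benzyloxy)-3-[(tert-butyldimethylsilyl)oxy]-N-methoxy-N-methyl-9-[(1E)-3-methylbuta-1,3-dien-1-yl]-2,3,6,7,8,9-hexahydrooxonine-2-carboxamide | CC(C)(C)[Si](C)(C)O[C@H]1/C=C\C[C@H](OCc2ccccc2)C[C@@H](/C=C/C(C)=C)O[C@H]1C(=O)N(C)OC | intermediate
23 | (2R,3S,4Z,7S,9S)-7-(benzyloxy)-3-[(tert-butyldimethylsilyl)oxy]-9-[(1E)-3-methylbuta-1,3-dien-1-yl]-2,3,6,7,8,9-hexahydrooxonine-2-carbaldehyde | CC(C)(C)[Si](C)(C)O[C@H]1/C=C\C[C@H](OCc2ccccc2)C[C@@H](/C=C/C(C)=C)O[C@H]1C=O | intermediate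
24 | oxonene tetraene: as 23 with the 2-formyl group replaced by (1E)-3-oxobut-1-en-1-yl (not isolated) | CC(C)(C)[Si](C)(C)O[C@H]1/C=C\C[C@H](OCc2ccccc2)C[C@@H](/C=C/C(C)=C)O[C@H]1/C=C/C(C)=O | intermediate
25 | 14-acetyl-7-(benzyloxy)-3-[(tert-butyldimethylsilyl)oxy]-12-methyl core 4Z,11-diene | CC(=O)[C@@H]1CC(C)=C[C@@H]2[C@H]1[C@@H]1O[C@H]2C[C@@H](OCc2ccccc2)C/C=C\[C@@H]1O[Si](C)(C)C(C)(C)C | intermediate
26 | 14-acetyl-7-(benzyloxy)-3-[(tert-butyldimethylsilyl)oxy]-12-methyl core 11-ene | CC(=O)[C@@H]1CC(C)=C[C@@H]2[C@H]1[C@@H]1O[C@H]2C[C@@H](OCc2ccccc2)CCC[C@@H]1O[Si](C)(C)C(C)(C)C | intermediate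
27 | 7-(benzyloxy)-3-[(tert-butyldimethylsilyl)oxy]-12-methyl-14-(prop-1-en-2-yl) core 11-ene | C=C(C)[C@@H]1CC(C)=C[C@@H]2[C@H]1[C@@H]1O[C@H]2C[C@@H](OCc2ccccc2)CCC[C@@H]1O[Si](C)(C)C(C)(C)C | intermediate
28 | 7-(benzyloxy)-12-methyl-14-(prop-1-en-2-yl) core 11-en-3-ol | C=C(C)[C@@H]1CC(C)=C[C@@H]2[C@H]1[C@@H]1O[C@H]2C[C@@H](OCc2ccccc2)CCC[C@@H]1O | intermediate
29 | 7-(benzyloxy)-12-methyl-14-(prop-1-en-2-yl) core 11-en-3-one | C=C(C)[C@@H]1CC(C)=C[C@@H]2[C@H]1[C@@H]1O[C@H]2C[C@@H](OCc2ccccc2)CCCC1=O | intermediate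
30 | (3S)-7-(benzyloxy)-3,12-dimethyl-14-(prop-1-en-2-yl) core 11-en-3-ol | C=C(C)[C@@H]1CC(C)=C[C@@H]2[C@H]1[C@@H]1O[C@H]2C[C@@H](OCc2ccccc2)CCC[C@]1(C)O | intermediate
31 | B-alkyl-9-borabicyclo[3.3.1]nonane adduct of 30 at C16, 15S (not isolated) | C(B1C2CCCC1CCC2)[C@H](C)[C@@H]1CC(C)=C[C@@H]2[C@H]1[C@@H]1O[C@H]2C[C@@H](OCc2ccccc2)CCC[C@]1(C)O | intermediate
32 | (3S,15R)-7-(benzyloxy)-3,12-dimethyl-14-(1-hydroxypropan-2-yl) core 11-en-3-ol | OC[C@H](C)[C@@H]1CC(C)=C[C@@H]2[C@H]1[C@@H]1O[C@H]2C[C@@H](OCc2ccccc2)CCC[C@]1(C)O | intermediate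
33 | C16 triflate of 32 (not isolated) | FC(F)(F)S(=O)(=O)OC[C@H](C)[C@@H]1CC(C)=C[C@@H]2[C@H]1[C@@H]1O[C@H]2C[C@@H](OCc2ccccc2)CCC[C@]1(C)O | intermediate
34 | (15R)-7-(benzyloxy)-3,12-dimethyl-3,16-epoxy core 11-ene | CC1=C[C@@H]2[C@@H]3[C@@H](C1)[C@@H](C)CO[C@@]1(C)CCC[C@H](OCc4ccccc4)C[C@@H]2O[C@@H]31 | intermediate
35 | C11 monoalkylborane from 34, boron trans to the C12 methyl (not isolated) | B[C@@H]1[C@@H]2[C@@H]3[C@@H](C[C@H]1C)[C@@H](C)CO[C@@]1(C)CCC[C@H](OCc4ccccc4)C[C@@H]2O[C@@H]31 | intermediate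
36 | (11S,12R)-7-(benzyloxy)-3,12-dimethyl-3,16-epoxy core 11-ol | O[C@@H]1[C@@H]2[C@@H]3[C@@H](C[C@H]1C)[C@@H](C)CO[C@@]1(C)CCC[C@H](OCc4ccccc4)C[C@@H]2O[C@@H]31 | intermediate
37 | (12R)-7-(benzyloxy)-3,12-dimethyl-3,16-epoxy core 11-one | O=C1[C@@H]2[C@@H]3[C@@H](C[C@H]1C)[C@@H](C)CO[C@@]1(C)CCC[C@H](OCc4ccccc4)C[C@@H]2O[C@@H]31 | intermediate
38 | (11R,12R)-7-(benzyloxy)-3,12-dimethyl-3,16-epoxy core 11-ol | O[C@H]1[C@@H]2[C@@H]3[C@@H](C[C@H]1C)[C@@H](C)CO[C@@]1(C)CCC[C@H](OCc4ccccc4)C[C@@H]2O[C@@H]31 | intermediate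
39 | (11R,12R)-7-(benzyloxy)-3,12-dimethyl-3,16-epoxy core 11-yl acetate | CC(=O)O[C@H]1[C@@H]2[C@@H]3[C@@H](C[C@H]1C)[C@@H](C)CO[C@@]1(C)CCC[C@H](OCc4ccccc4)C[C@@H]2O[C@@H]31 | intermediate
40 | (11R,12R)-7-hydroxy-3,12-dimethyl-3,16-epoxy core 11-yl acetate | CC(=O)O[C@H]1[C@@H]2[C@@H]3[C@@H](C[C@H]1C)[C@@H](C)CO[C@@]1(C)CCC[C@H](O)C[C@@H]2O[C@@H]31 | intermediate
41 | CNP0288436.2, (1S,2S,3S,9S,10R,11R,12R,14S,15R)-11-acetoxy-3,12-dimethyl-3,16-epoxy core 7-one | CC(=O)O[C@H]1[C@@H]2[C@@H]3[C@@H](C[C@H]1C)[C@@H](C)CO[C@@]1(C)CCCC(=O)C[C@@H]2O[C@@H]31 | target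

**Step count and risks**
Total steps: 29. Longest linear sequence: 29 steps (1 to 41); compounds 8, 10 and 13 enter as single building blocks.

Most likely to fail:

Step 16 (Wittig / intramolecular Diels–Alder). The facial and exo selectivity rest on the conformation of a Z-oxonene whose ring alkene sits at C4=C5, so the cycloaddition may be slow or unselective. Fallback: remove the ring alkene before the cycloaddition. Set out from 18 and hydrogenate C4=C5 (H2, RhCl(PPh3)3) to the saturated oxonane amide F1. DDQ then gives the primary alcohol F2. TEMPO/PhI(OAc)2 followed by Ph3P=CHC(O)CH3 gives the enone F4 by way of the aldehyde F3. Ph3P=CH2 gives the diene F5, and i-Bu2AlH gives the aldehyde F6. Wittig reaction with Ph3P=CHC(O)CH3 gives the triene enone F7, whose cycloaddition delivers 26 directly. The route is rejoined at 26 and step 17 is no longer needed.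

Step 21 (methyl addition to the C3 ketone). The facial selectivity is substrate-controlled and could favour the C3 epimer. Fallback: form the C3–O bond from the tethered C16 hydroxyl, which can only reach the face of C3 turned toward C14, and take the methyl group from an exocyclic methylene. Set out from 28 and hydroborate the isopropenyl group (9-BBN; NaOH, H2O2) by way of the borane F8 to the diol F9. Silylate the primary hydroxyl (TBSCl, imidazole) to the silyl ether F10, and oxidise (Dess–Martin periodinane) to the ketone F11. Methylenate (Ph3P=CH2) to the exocyclic alkene F12 and desilylate (Bu4NF) to the alkenol F13. Intramolecular alkoxymercuration (Hg(OCOCF3)2, CH2Cl2, −20 °C) gives the organomercurial F14, which NaBH4/NaOH reduces to 34; the cis-fused oxepane, which is the target configuration, is expected to be the less strained outcome. The route is rejoined at 34.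

Step 22 (hydroboration setting C15). An isopropenyl group beside a ring stereocentre can give low or reversed selectivity with a dialkylborane. Fallback: switch from the four-centre addition to metal-catalysed hydroboration, which proceeds by alkene insertion into a rhodium hydride and shows the opposite facial preference for 1,1-disubstituted alkenes flanked by a stereocentre. Set out from 30 and treat with catecholborane and RhCl(PPh3)3 in THF to give the catechol boronate F15. Oxidise with NaOH/H2O2 to 32, where the route is rejoined. This helps if 9-BBN favours the wrong epimer, not if it is merely unselective.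

**Further compounds**
F1 | step 16 | (2R,3S,7S,9S)-7-(benzyloxy)-3-[(tert-butyldimethylsilyl)oxy]-N-methoxy-9-{[(4-methoxybenzyl)oxy]methyl}-N-methyloxonane-2-carboxamide | CC(C)(C)[Si](C)(C)O[C@H]1CCC[C@H](OCc2ccccc2)C[C@@H](COCc2ccc(OC)cc2)O[C@H]1C(=O)N(C)OC
F2 | step 16 | 9-(hydroxymethyl) analogue of F1 | CC(C)(C)[Si](C)(C)O[C@H]1CCC[C@H](OCc2ccccc2)C[C@@H](CO)O[C@H]1C(=O)N(C)OC
F3 | step 16 | 9-formyl analogue of F1 | CC(C)(C)[Si](C)(C)O[C@H]1CCC[C@H](OCc2ccccc2)C[C@@H](C=O)O[C@H]1C(=O)N(C)OC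
F4 | step 16 | 9-[(1E)-3-oxobut-1-en-1-yl] analogue of F1 | CC(C)(C)[Si](C)(C)O[C@H]1CCC[C@H](OCc2ccccc2)C[C@@H](/C=C/C(C)=O)O[C@H]1C(=O)N(C)OC
F5 | step 16 | 9-[(1E)-3-methylbuta-1,3-dien-1-yl] analogue of F1 | CC(C)(C)[Si](C)(C)O[C@H]1CCC[C@H](OCc2ccccc2)C[C@@H](/C=C/C(C)=C)O[C@H]1C(=O)N(C)OC
F6 | step 16 | (2R,3S,7S,9S)-7-(benzyloxy)-3-[(tert-butyldimethylsilyl)oxy]-9-[(1E)-3-methylbuta-1,3-dien-1-yl]oxonane-2-carbaldehyde | CC(C)(C)[Si](C)(C)O[C@H]1CCC[C@H](OCc2ccccc2)C[C@@H](/C=C/C(C)=C)O[C@H]1C=O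
F7 | step 16 | saturated-oxonane triene enone (4,5-dihydro analogue of 24) | CC(C)(C)[Si](C)(C)O[C@H]1CCC[C@H](OCc2ccccc2)C[C@@H](/C=C/C(C)=C)O[C@H]1/C=C/C(C)=O
F8 | step 21 | B-alkyl-9-borabicyclo[3.3.1]nonane adduct of 28 at C16 | C(B1C2CCCC1CCC2)[C@H](C)[C@@H]1CC(C)=C[C@@H]2[C@H]1[C@@H]1O[C@H]2C[C@@H](OCc2ccccc2)CCC[C@@H]1O
F9 | step 21 | (15R)-7-(benzyloxy)-12-methyl-14-(1-hydroxypropan-2-yl) core 11-en-3-ol | OC[C@H](C)[C@@H]1CC(C)=C[C@@H]2[C@H]1[C@@H]1O[C@H]2C[C@@H](OCc2ccccc2)CCC[C@@H]1O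
F10 | step 21 | 16-O-tert-butyldimethylsilyl ether of F9 | CC(C)(C)[Si](C)(C)OC[C@H](C)[C@@H]1CC(C)=C[C@@H]2[C@H]1[C@@H]1O[C@H]2C[C@@H](OCc2ccccc2)CCC[C@@H]1O
F11 | step 21 | 3-ketone of F10 | CC(C)(C)[Si](C)(C)OC[C@H](C)[C@@H]1CC(C)=C[C@@H]2[C@H]1[C@@H]1O[C@H]2C[C@@H](OCc2ccccc2)CCCC1=O
F12 | step 21 | 3-methylene compound from F11 | CC(C)(C)[Si](C)(C)OC[C@H](C)[C@@H]1CC(C)=C[C@@H]2[C@H]1[C@@H]1O[C@H]2C[C@@H](OCc2ccccc2)CCCC1=C
F13 | step 21 | (15R)-7-(benzyloxy)-12-methyl-3-methylene core 11-en-16-ol | OC[C@H](C)[C@@H]1CC(C)=C[C@@H]2[C@H]1[C@@H]1O[C@H]2C[C@@H](OCc2ccccc2)CCCC1=C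
F14 | step 21 | oxepane organomercurial, 34 with C18 carrying HgOCOCF3 | CC1=C[C@@H]2[C@@H]3[C@@H](C1)[C@@H](C)CO[C@@]1(C[Hg]OC(=O)C(F)(F)F)CCC[C@H](OCc4ccccc4)C[C@@H]2O[C@@H]31
F15 | step 22 | C16 catechol boronate of 30 (15S) | C(B1Oc2ccccc2O1)[C@H](C)[C@@H]1CC(C)=C[C@@H]2[C@H]1[C@@H]1O[C@H]2C[C@@H](OCc2ccccc2)CCC[C@]1(C)O
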